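Read the winter run at 20.0 min, when its whole feed has gone in: target and starting material together come to 91.0 %, so 9.00 % of the charge is missing. The protic impurity charged in that run equals 10.0 % of the starting material. Take the plain one-to-one case as the zero of the scale, one impurity molecule spoiling one molecule of starting material. Then the impurity's claim is c(protic impurity) divided by c(starting material) in the charge, the share it can take if it is used up. For amber that is 33.3 %, and for grey 10.0 %.

| flask | starting material | reagent | protic impurity | free catalyst | temperature | remark | time |
|---|---|---|---|---|---|---|---|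
| winter | 0.050 M (fed, over 15 min) | 0.17 M | 5 mM | 0.25 mM | −25 °C | run made earlier; the fed solution adds 0.10 times the starting volume |  |
| midnight | 0.050 M (fed, over 15 min) | 0.28 M | 5 mM | 0.25 mM | −5 °C | run made earlier; the fed solution adds 0.10 times the starting volume |  |
| noon | 0.050 M (fed, over 15 min) | 0.69 M | 5 mM | 0.25 mM | −25 °C | run made earlier; the fed solution adds 0.10 times the starting volume |  |
| autumn | 0.025 M (fed, over 15 min) | 0.15 M | 5 mM | 0.25 mM | −5 °C | run made earlier; the fed solution adds 0.10 times the starting volume |  |
| grey | 0.050 M (fed, over 15 min) | 0.150 M | 5.00 mM | 0.25 mM |  | at −20 °C until 15 min, from then on at 10 °C; the fed solution adds 0.10 times the starting volume | 40 min |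
| amber | 0.015 M (fed, over 15 min) | 0.600 M | 5.00 mM | 0.25 mM |  | at 10 °C throughout; the fed solution adds 0.10 times the starting volume | 40 min |

| run | time / min | target / % | starting material / % |
|---|---|---|---|
| winter | 2.00 | 0 | 10 |
| winter | 5.00 | 3 | 26 |
| winter | 10.0 | 15 | 47 |
| winter | 15.0 | 25 | 70 |
| winter | 20.0 | 30 | 61 |
| midnight | 2.00 | 6 | 8 |
| midnight | 4.00 | 10 | 18 |
| midnight | 6.00 | 22 | 18 |
| midnight | 8.00 | 24 | 26 |
| midnight | 10.0 | 28 | 30 |
| noon | 4.00 | 8 | 17 |
| noon | 8.00 | 31 | 23 |
| noon | 12.0 | 50 | 29 |
| noon | 15.0 | 65 | 31 |
| noon | 20.0 | 82 | 17 |
| autumn | 1.00 | 1 | 6 |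
| autumn | 2.50 | 1 | 8 |
| autumn | 5.00 | 10 | 24 |
| autumn | 8.00 | 18 | 28 |
| autumn | 10.0 | 20 | 37 |

(each reading ± 1.5 percentage points)

- amounts are per litre of the starting volume; all of the dose is in the solution fed
- what was read earlier has a scatter of 1.5 percentage points, one standard deviation
- percentages count the whole charge, also what has not yet gone in

1. the flask that ends with the higher amount of target, in percent of the starting material charged, or "neither" when 2 percentage points or less lies between them (grey / amber / neither)
2. final target, as a percentage of the starting material charged, in grey
3. final target, as a percentage of the starting material charged, in amber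

Now turn the settings. By hand, a smaller charge of starting material raises the claim, the impurity being the same. The autumn run, with a claim of 20.0 %, already lacks 9.67 % of its charge at 10.0 min, counted against the 66.7 % fed by then.

By hand, more reagent hurries the target along, so starting material waits less for the impurity. The noon run at 20.0 min shows this: its gap is 1.00 %, less than winter's, with a scatter of 1.5 percentage points on each reading. So the claim is a ceiling, not a bill.

By hand, warmth speeds both paths. The midnight run, at −5 °C with 0.28 M of reagent, lacks 8.67 % at 10.0 min, counted against the 66.7 % fed by then.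

Amber stands at 10 °C, warmer than those runs, so my own reckoning lets its impurity take the full claim and the rest of the starting material become target, which gives 66.7 %. For grey I take winter's 25 % at the end of the feed and its late pace, the rise to 30 % by 20.0 min, held to the end. That gives 50.0 %, below the 90.0 % that grey's claim leaves.

The forecast names amber too, but with 29 % for grey and 90 % for amber, on the ground that “target made before the catalyst dies scales with reagent”.

Grey ends at 48.6 % and amber at 72.2 %, so amber gives more.

reagent + free catalyst ⇌ catalyst intermediate A (K = 3.60 /M, k = 1.10 /M/s, Ea = 35.0 kJ/mol, ΔH = −27.0 kJ/mol); starting material + catalyst intermediate A ⇌ catalyst intermediate B (K = 9.70 /M, k = 65.0 /M/s, Ea = 43.0 kJ/mol, ΔH = −27.0 kJ/mol); catalyst intermediate B → free catalyst + target (k = 24.0 /s, Ea = 48.0 kJ/mol); 2 starting material → self-condensation product (k = 4.20 × 10⁻⁵ /M/s, Ea = 64.0 kJ/mol); starting material + protic impurity → quenched substrate (k = 0.0650 /M/s, Ea = 39.0 kJ/mol); 2 free catalyst → spent catalyst (k = 4.40 /M/s, Ea = 47.0 kJ/mol); (constants at −20 °C) In amber, 21 % of the protic impurity is still there at 40.0 min, and quenched substrate stands at 26.2 % of the starting material charged. The claim times the part of the impurity spent gives 26.3 %. The flask like amber but with 0.0060 M of starting material has a claim of 83.3 % and keeps 61 % of its impurity, which reckons to 32.5 %, and it holds 32.2 % of quenched substrate.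

(All runs were generated by integration for an exercise; scatter was added.)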